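**Retrosynthetic overview**
1. Target 8 (all-cis oxolane diol) ⇐ diester bis-pivalate 7 by one LiAlH4 reduction (esters → CH2OH, pivalates → ArOH).
2. 7 ⇐ tetrasubstituted furan 6 by one-face catalytic hydrogenation, which sets all four stereocentres as all-cis.
3. 6 ⇐ 1,4-diketone 5 (Paal–Knorr) ⇐ aldehyde 2 acting as an acyl anion (thiazolylidene, Stetter) + aroylfumarate 4: the key C–C bond.
4. 4 ⇐ aldehyde 2 + DMAD 3 (pyridine-catalysed formal hydroacylation); 2 ⇐ syringaldehyde 1 + pivaloyl chloride.
5. Ring order: the furan is the only ring built (step 3); it is then saturated to the oxolane (step 4).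

Assumption: the SMILES describes the all-cis 2,3,4,5-tetrasubstituted oxolane, which has a mirror plane (meso; 2R,3R,4S,5S ≡ 2S,3S,4R,5R), so only relative configuration has to be controlled and no enantiocontrol is needed.

**Route**

Step 1
Reactants: 1 syringaldehyde (4-hydroxy-3,5-dimethoxybenzaldehyde)
Product: 2 4-formyl-2,6-dimethoxyphenyl 2,2-dimethylpropanoate
Conditions: pivaloyl chloride (1.2 equiv), Et3N (1.5 equiv), 4-(dimethylamino)pyridine (5 mol %), CH2Cl2, 0 °C → rt
Reagents that add atoms: pivaloyl chloride, CC(C)(C)C(=O)Cl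
Why: DMAP-catalysed O-acylation of the phenol (nucleophilic acyl substitution) gives a hindered aryl pivalate that removes the acidic OH, makes the aldehyde more electrophilic for steps 2 and 3, withstands amine, acid and hydrogenation conditions and is cleaved by the hydride of step 5; no stereocentre is involved.

Step 2
Reactants: 2 4-formyl-2,6-dimethoxyphenyl 2,2-dimethylpropanoate; 3 dimethyl acetylenedicarboxylate (DMAD)
Product: 4 dimethyl (2E)-2-[4-(2,2-dimethylpropanoyloxy)-3,5-dimethoxybenzoyl]but-2-enedioate
Conditions: pyridine (20 mol %), DME, −10 °C → rt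
Reagents that add atoms: none
Why: Pyridine-catalysed formal hydroacylation of DMAD (nucleophilic catalysis of the Morita–Baylis–Hillman type, a known route to 2-aroylfumarates from electron-poor benzaldehydes): pyridine adds to 3, the zwitterionic vinyl anion adds to the aldehyde of 2, and a 1,3-proton shift followed by loss of pyridine gives the enedioate, whose geometry is irrelevant because both alkene carbons become furan carbons.

Step 3
Reactants: 4 dimethyl (2E)-2-[4-(2,2-dimethylpropanoyloxy)-3,5-dimethoxybenzoyl]but-2-enedioate; 2 4-formyl-2,6-dimethoxyphenyl 2,2-dimethylpropanoate (1.3 equiv)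
Product: 6 dimethyl 2,5-bis[4-(2,2-dimethylpropanoyloxy)-3,5-dimethoxyphenyl]furan-3,4-dicarboxylate, via diaroylsuccinate diketone 5 (not isolated)
Conditions: 3-ethyl-5-(2-hydroxyethyl)-4-methylthiazolium bromide (20 mol %), Et3N (0.5 equiv), 1,4-dioxane, 70 °C; evaporate; then p-toluenesulfonic acid monohydrate (TsOH·H2O, 0.3 equiv), PhMe, reflux (Dean–Stark)
Reagents that add atoms: none
Why: Stetter reaction then Paal–Knorr furan synthesis: the thiazol-2-ylidene converts a second molecule of 2 into its Breslow intermediate, an acyl anion equivalent that adds to the ester-bearing CH terminus of the doubly activated alkene 4 (β to both the ketone and the geminal ester), so that two carbons that are both electrophilic in their parent compounds are joined, and acid-catalysed cyclodehydration of the resulting 1,4-diketone 5 gives the aromatic furan and erases the two stereocentres of 5.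

Step 4
Reactants: 6 dimethyl 2,5-bis[4-(2,2-dimethylpropanoyloxy)-3,5-dimethoxyphenyl]furan-3,4-dicarboxylate
Product: 7 dimethyl (2R,3S,4R,5S)-2,5-bis[4-(2,2-dimethylpropanoyloxy)-3,5-dimethoxyphenyl]oxolane-3,4-dicarboxylate (all-cis, meso)
Conditions: H2 (50 bar), 10% Pd/C, EtOAc, 50 °C, stopped after uptake of 2 equiv H2
Reagents that add atoms: none
Why: Heterogeneous catalytic hydrogenation adds all four hydrogens to the face of the furan that lies on the metal (and any 2,3-dihydrofuran that desorbs re-adsorbs through its less hindered, hydrogen-bearing face), so the two aryl groups and the two esters end up on the same side and the four stereocentres of the meso all-cis oxolane are set together, as known for tetrasubstituted 2,5-diarylfurans; the acyloxy groups and the β-esters slow hydrogenolysis of the benzylic C–O bonds in neutral EtOAc.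

Step 5
Reactants: 7 dimethyl (2R,3S,4R,5S)-2,5-bis[4-(2,2-dimethylpropanoyloxy)-3,5-dimethoxyphenyl]oxolane-3,4-dicarboxylate
Product: 8 [(2R,3R,4S,5S)-2,5-bis(4-hydroxy-3,5-dimethoxyphenyl)oxolane-3,4-diyl]dimethanol (all-cis, meso; the target)
Conditions: LiAlH4 (6 equiv), THF, −20 °C → rt; aq. potassium sodium tartrate work-up at pH about 7
Reagents that add atoms: none
Why: LiAlH4 reduction converts both methyl esters into primary alcohols and cleaves both aryl pivalates to the phenols in one operation; hydride addition to the esters at low temperature outruns enolisation, and the near-neutral tartrate work-up avoids quinone-methide-type opening at the benzylic ether carbons, so the all-cis configuration set in step 4 is kept.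

**Compound list**
1 | syringaldehyde (4-hydroxy-3,5-dimethoxybenzaldehyde) | COc1cc(C=O)cc(OC)c1O | starting material
2 | 4-formyl-2,6-dimethoxyphenyl 2,2-dimethylpropanoate | COc1cc(C=O)cc(OC)c1OC(=O)C(C)(C)C | intermediate
3 | dimethyl acetylenedicarboxylate (dimethyl but-2-ynedioate) | COC(=O)C#CC(=O)OC | starting material
4 | dimethyl (2E)-2-[4-(2,2-dimethylpropanoyloxy)-3,5-dimethoxybenzoyl]but-2-enedioate | COC(=O)/C=C(/C(=O)OC)C(=O)c1cc(OC)c(OC(=O)C(C)(C)C)c(OC)c1 | intermediate
5 | dimethyl 2,3-bis[4-(2,2-dimethylpropanoyloxy)-3,5-dimethoxybenzoyl]butanedioate (mixture of diastereomers, not isolated) | COC(=O)C(C(=O)c1cc(OC)c(OC(=O)C(C)(C)C)c(OC)c1)C(C(=O)OC)C(=O)c1cc(OC)c(OC(=O)C(C)(C)C)c(OC)c1 | intermediate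
6 | dimethyl 2,5-bis[4-(2,2-dimethylpropanoyloxy)-3,5-dimethoxyphenyl]furan-3,4-dicarboxylate | COC(=O)c1c(-c2cc(OC)c(OC(=O)C(C)(C)C)c(OC)c2)oc(-c2cc(OC)c(OC(=O)C(C)(C)C)c(OC)c2)c1C(=O)OC | intermediate
7 | dimethyl (2R,3S,4R,5S)-2,5-bis[4-(2,2-dimethylpropanoyloxy)-3,5-dimethoxyphenyl]oxolane-3,4-dicarboxylate (all-cis, meso) | COc1cc([C@H]2O[C@@H](c3cc(OC)c(OC(=O)C(C)(C)C)c(OC)c3)[C@@H](C(=O)OC)[C@H]2C(=O)OC)cc(OC)c1OC(=O)C(C)(C)C | intermediate
8 | [(2R,3R,4S,5S)-2,5-bis(4-hydroxy-3,5-dimethoxyphenyl)oxolane-3,4-diyl]dimethanol (all-cis, meso) | COc1cc([C@H]2O[C@@H](c3cc(OC)c(O)c(OC)c3)[C@@H](CO)[C@H]2CO)cc(OC)c1O | target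

**Totals**
Total step count: 5.
Longest linear sequence: 5 steps (1 → 2 → 4 → 6 → 7 → 8; aldehyde 2 enters a second time in step 3).

**Steps most likely to fail, with fallbacks**

Step 2 is the first risk: the pyridine–DMAD zwitterion may oligomerise DMAD faster than it adds to aldehyde 2. The fallback sets out from 2 and makes the same bond with the acyl anion first. A Stetter reaction of 2 with commercial dimethyl fumarate (same thiazolium bromide, Et3N, dioxane, 70 °C) gives dimethyl 2-[4-(2,2-dimethylpropanoyloxy)-3,5-dimethoxybenzoyl]butanedioate F1. Bromination at the β-keto ester carbon with N-bromosuccinimide in CH2Cl2 gives dimethyl 2-bromo-2-[4-(2,2-dimethylpropanoyloxy)-3,5-dimethoxybenzoyl]butanedioate F2. Excess Et3N then eliminates HBr, and the route is rejoined at 4.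

Step 3 is the second risk: the Stetter addition to the trisubstituted alkene 4 may lose out to benzoin formation or to base-induced polymerisation of 4. The fallback sets out from 2 and builds diketone 5 through its central C–C bond instead. SnCl2-catalysed Roskamp homologation of 2 with methyl diazoacetate (CH2Cl2, rt) gives methyl 3-[4-(2,2-dimethylpropanoyloxy)-3,5-dimethoxyphenyl]-3-oxopropanoate F3. Its sodium enolate (NaH, THF, 0 °C) is treated with I2 (0.5 equiv). The methyl 2-iodo-3-[4-(2,2-dimethylpropanoyloxy)-3,5-dimethoxyphenyl]-3-oxopropanoate F4 formed in the flask acts as an enolonium equivalent and is alkylated by a second enolate. The route is rejoined at 5, which is cyclodehydrated with TsOH·H2O as before to give 6.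

Step 4 is the third risk: the push–pull furan diester 6 may stop at the dihydrofuran, or forcing conditions may cleave a benzylic C–O bond. The fallback sets out from 6 and reverses the order of the last two operations. LiAlH4 (THF, 0 °C → rt) first gives [2,5-bis(4-hydroxy-3,5-dimethoxyphenyl)furan-3,4-diyl]dimethanol F5. This electron-rich furan is then hydrogenated from one face over Rh/Al2O3 (5 wt %, H2 4 bar, MeOH, rt), conditions that are far milder and cause little hydrogenolysis. The route is rejoined directly at target 8.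

**Further compounds**
F1 | step 2 | dimethyl 2-[4-(2,2-dimethylpropanoyloxy)-3,5-dimethoxybenzoyl]butanedioate (racemic) | COC(=O)CC(C(=O)OC)C(=O)c1cc(OC)c(OC(=O)C(C)(C)C)c(OC)c1
F2 | step 2 | dimethyl 2-bromo-2-[4-(2,2-dimethylpropanoyloxy)-3,5-dimethoxybenzoyl]butanedioate (racemic) | COC(=O)CC(Br)(C(=O)OC)C(=O)c1cc(OC)c(OC(=O)C(C)(C)C)c(OC)c1
F3 | step 3 | methyl 3-[4-(2,2-dimethylpropanoyloxy)-3,5-dimethoxyphenyl]-3-oxopropanoate | COC(=O)CC(=O)c1cc(OC)c(OC(=O)C(C)(C)C)c(OC)c1
F4 | step 3 | methyl 2-iodo-3-[4-(2,2-dimethylpropanoyloxy)-3,5-dimethoxyphenyl]-3-oxopropanoate (racemic, not isolated) | COC(=O)C(I)C(=O)c1cc(OC)c(OC(=O)C(C)(C)C)c(OC)c1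
F5 | step 4 | [2,5-bis(4-hydroxy-3,5-dimethoxyphenyl)furan-3,4-diyl]dimethanol | COc1cc(-c2oc(-c3cc(OC)c(O)c(OC)c3)c(CO)c2CO)cc(OC)c1O
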